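**Plan**

1. Numbering: isoquinoline C1–C8a; naphthalene primed, with C8' on the biaryl axis, OMe on C4' and C5', Me on C2'. The enabling feature is the naphthalene ring C5'–C8': C8' is para to the oxygen-bearing C5', and C6' and C7' are plain CH, so this ring is the phenol tautomer of a 4-aryl-4H-naphthalen-1-one whose C6'=C7' bond alkene metathesis can make.
2. Retrosynthetic cuts, in order: N–CH3 (back to N–CO2Me) and C5'O–CH3; C6'=C7' (metathesis, C8' back to an sp3 methine); C4a'–C5' (aryllithium + acrolein); C8'–C7' (diarylmethyl cation + vinyl borate); C5–C8' (aryllithium + aldehyde); then C1–C8a (Bischler–Napieralski) and C4–C4a (sulfamidate opening).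
3. Forward: the nitrogen ring of the isoquinoline closes first (steps 1–8). The brominated benzaldehyde (step 9) is attached at C5 (step 10) and the two vinyl groups are installed (steps 11–13). The second naphthalene ring closes last (step 14), followed by O-methylation and carbamate reduction.
4. Stereochemistry: C3 (S) is bought with N-Boc-L-alaninol (one step from L-alaninol). C1 (R) is set by substrate-controlled NaBH4 reduction of the 3,4-dihydroisoquinoline, cis to the C3 methyl. The C8' methine is carried as both epimers and disappears into the axis.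
5. Remark: the target structure defines C1 and C3 only and leaves the C5–C8' axis open, so both atropo-diastereomers are taken as the target.

Key step: step 14

**Route**

Step 1
Reactants: 1 tert-butyl N-[(2S)-1-hydroxypropan-2-yl]carbamate (N-Boc-L-alaninol)
Product: 2 tert-butyl (4S)-4-methyl-1,2,3-oxathiazolidine-3-carboxylate 2-oxide (both sulfur epimers)
Conditions: SOCl2, pyridine, MeCN, −40 °C → rt
Reagents that add atoms: thionyl chloride, O=S(Cl)Cl
Why: Cyclic sulfamidite formation, in which SOCl2 sulfinylates the primary alcohol and the carbamate N–H closes the five-membered ring while pyridine takes up HCl, is the routine first stage of sulfamidate synthesis from N-Boc 1,2-amino alcohols and does not touch the C–N stereocentre.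

Step 2
Reactants: 2 cyclic sulfamidite
Product: 3 tert-butyl (4S)-4-methyl-1,2,3-oxathiazolidine-3-carboxylate 2,2-dioxide
Conditions: RuCl3·xH2O (cat.), NaIO4, MeCN/H2O, 0 °C
Reagents that add atoms: sodium periodate, [Na+].[O-]I(=O)(=O)=O
Why: Catalytic ruthenium tetroxide oxidation (RuO4 formed from RuCl3 and NaIO4) turns the sulfinyl into the sulfonyl group, removes the sulfur stereocentre and gives the activated cyclic sulfamidate.

Step 3
Reactants: 3 cyclic sulfamidate; 4 1-bromo-3,5-dimethoxybenzene
Product: 7 tert-butyl N-[(2S)-1-(3,5-dimethoxyphenyl)propan-2-yl]carbamate, via (3,5-dimethoxyphenyl)magnesium bromide 5 (not isolated), via bromomagnesium N-sulfamate 6 (not isolated)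
Conditions: 4, Mg, THF, reflux; then 3, CuI (10 mol %), THF, −30 → 0 °C; then 10% aq. citric acid, rt
Reagents that add atoms: none
Why: CuI-catalysed SN2 ring opening of the cyclic sulfamidate by the aryl Grignard reagent at the oxygen-bearing CH2, followed by mild acid hydrolysis of the N-sulfamate, forms the C4–C4a bond without touching the neighbouring stereocentre, so the S configuration of 1 becomes C3 of the isoquinoline.

Step 4
Reactants: 7 N-Boc amine
Product: 9 N-[(2S)-1-(3,5-dimethoxyphenyl)propan-2-yl]acetamide, via ammonium chloride 8 (not isolated)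
Conditions: 4 M HCl in dioxane, rt; evaporate; Ac2O, Et3N, CH2Cl2, 0 °C → rt
Reagents that add atoms: acetic anhydride, CC(=O)OC(C)=O
Why: Acidolytic Boc cleavage followed by N-acetylation of the amine salt are standard operations and bring in the two carbons that become C1 and its methyl group.

Step 5
Reactants: 9 acetamide
Product: 10 (3S)-6,8-dimethoxy-1,3-dimethyl-3,4-dihydroisoquinoline
Conditions: POCl3, MeCN, reflux
Reagents that add atoms: none
Why: Bischler–Napieralski cyclodehydration onto a ring activated by two methoxy groups can give only the 6,8-dimethoxy pattern, because both positions ortho to the side chain are equivalent (each para to one methoxy and ortho to the other), and C3 cannot epimerise under these conditions.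

Step 6
Reactants: 10 3,4-dihydroisoquinoline
Product: 11 (1R,3S)-6,8-dimethoxy-1,3-dimethyl-1,2,3,4-tetrahydroisoquinoline
Conditions: NaBH4, MeOH, 0 °C
Reagents that add atoms: none
Why: Borohydride reduction of the cyclic imine should deliver hydride to C1 on the face away from the C3 methyl group (axial attack on the half-chair with that methyl pseudo-equatorial), which places the two methyl groups cis and sets C1 as R, the usual outcome for 1,3-dimethyl-3,4-dihydroisoquinolines.

Step 7
Reactants: 11 cis-tetrahydroisoquinoline
Product: 12 methyl (1R,3S)-6,8-dimethoxy-1,3-dimethyl-3,4-dihydroisoquinoline-2(1H)-carboxylate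
Conditions: ClCO2Me, Et3N, CH2Cl2, 0 °C
Reagents that add atoms: methyl chloroformate, COC(=O)Cl
Why: N-Acylation with a chloroformate gives the methyl carbamate, which removes the basicity of nitrogen for the later acid, oxidation and ruthenium steps and already holds the carbon of the final N-methyl group.

Step 8
Reactants: 12 methyl carbamate
Product: 13 methyl (1R,3S)-5-bromo-6,8-dimethoxy-1,3-dimethyl-3,4-dihydroisoquinoline-2(1H)-carboxylate
Conditions: NBS (1.0 equiv), MeCN, 0 °C
Reagents that add atoms: N-bromosuccinimide, O=C1CCC(=O)N1Br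
Why: Electrophilic aromatic bromination should go to C5, which is para to the C8 methoxy and ortho to the C6 methoxy group, rather than to C7, which is wedged between two methoxy groups, as is usual for 6,8-dioxygenated tetrahydroisoquinolines.

Step 9
Reactants: 14 3-methoxy-5-methylbenzaldehyde
Product: 18 2-bromo-3-methoxy-5-methylbenzaldehyde, via lithium α-amino alkoxide 15 (not isolated), via 2-lithio α-amino alkoxide 16 (not isolated), via 2-bromo α-amino alkoxide 17 (not isolated)
Conditions: Me2NCH2CH2N(Me)Li (from Me2NCH2CH2NHMe and n-BuLi), THF, −20 °C; n-BuLi (3 equiv), −20 °C; BrCl2C–CCl2Br, −78 °C → rt; then H2O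
Reagents that add atoms: 1,2-dibromo-1,1,2,2-tetrachloroethane, ClC(Cl)(Br)C(Cl)(Cl)Br
Why: Directed ortho-lithiation through an in situ α-amino alkoxide: the lithium amide adds to the aldehyde, which masks it and creates a chelating director that cooperates with the methoxy group to guide n-BuLi to C2, the one position between both directors, after which the aryllithium is brominated and aqueous work-up returns the aldehyde.

Step 10
Reactants: 13 5-bromo-tetrahydroisoquinoline carbamate; 18 2-bromo-3-methoxy-5-methylbenzaldehyde
Product: 20 methyl (1R,3S)-5-[(2-bromo-3-methoxy-5-methylphenyl)(hydroxy)methyl]-6,8-dimethoxy-1,3-dimethyl-3,4-dihydroisoquinoline-2(1H)-carboxylate (both carbinol epimers), via 5-lithio-tetrahydroisoquinoline carbamate 19 (not isolated)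
Conditions: 13, n-BuLi (1.05 equiv), THF, −78 °C; then 18, −78 °C; then H2O
Reagents that add atoms: none
Why: Bromine–lithium exchange followed by 1,2-addition of the aryllithium to the aldehyde forms the C5–C8' bond; at −78 °C exchange should be faster than attack on the methyl carbamate or carbamate-directed lithiation at C1, carbonyl addition faster than exchange with the aryl bromide of 18, and the uncontrolled carbinol centre is removed by ionisation in the next step.

Step 11
Reactants: 20 benzhydrol
Product: 21 methyl (1R,3S)-5-[1-(2-bromo-3-methoxy-5-methylphenyl)prop-2-en-1-yl]-6,8-dimethoxy-1,3-dimethyl-3,4-dihydroisoquinoline-2(1H)-carboxylate (both C8' epimers)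
Conditions: CH2=CHBF3K (3 equiv), HBF4·OEt2 (1.5 equiv), MeCN, 0 °C
Reagents that add atoms: potassium vinyltrifluoroborate, C=C[B-](F)(F)F.[K+]
Why: Brønsted acid-promoted SN1 substitution of a benzhydrol by a potassium alkenyltrifluoroborate: the hydroxyl leaves as water to give a diarylmethyl cation stabilised by the ortho C6 and para C8 methoxy groups, ipso attack of the vinyl borate with loss of BF3 forms the C8'–C7' bond, and the new methine centre arises as both epimers, which is acceptable because it later becomes the axis.

Step 12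
Reactants: 21 bromo diarylpropene
Product: 23 methyl (1R,3S)-5-{1-[2-(1-hydroxyprop-2-en-1-yl)-3-methoxy-5-methylphenyl]prop-2-en-1-yl}-6,8-dimethoxy-1,3-dimethyl-3,4-dihydroisoquinoline-2(1H)-carboxylate (diastereomer mixture), via aryllithium 22 (not isolated)
Conditions: n-BuLi (1.05 equiv), THF, −78 °C; then acrolein, −78 °C; then H2O
Reagents that add atoms: acrolein, C=CC=O
Why: Bromine–lithium exchange (assisted by the ortho methoxy group and expected at −78 °C to outrun removal of the hindered diarylallyl C–H) followed by 1,2-addition of the aryllithium to acrolein forms the C4a'–C5' bond and gives the aryl vinyl carbinol as a diastereomer mixture that converges on oxidation.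

Step 13
Reactants: 23 aryl vinyl carbinol
Product: 24 methyl (1R,3S)-5-[1-(2-acryloyl-3-methoxy-5-methylphenyl)prop-2-en-1-yl]-6,8-dimethoxy-1,3-dimethyl-3,4-dihydroisoquinoline-2(1H)-carboxylate (both C8' epimers)
Conditions: Dess–Martin periodinane, CH2Cl2, 0 °C → rt
Reagents that add atoms: none
Why: Dess–Martin oxidation of the secondary benzylic allylic alcohol gives the aryl vinyl ketone under neutral non-aqueous conditions that leave the terminal alkene, the carbamate and the electron-rich rings alone, and the enone is used at once to avoid polymerisation.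

Step 14
Reactants: 24 aryl vinyl ketone with ortho 1-arylallyl group
Product: 26 methyl (1R,3S)-5-(4-hydroxy-5-methoxy-7-methylnaphthalen-1-yl)-6,8-dimethoxy-1,3-dimethyl-3,4-dihydroisoquinoline-2(1H)-carboxylate (atropo-diastereomer mixture), via 4-aryl-4H-naphthalen-1-one 25 (not isolated)
Conditions: second-generation Grubbs catalyst (H2IMes)(PCy3)Cl2Ru=CHPh (5 mol %), degassed CH2Cl2 (5 mM), 40 °C; then Et3N (0.2 equiv), rt
Reagents that add atoms: none
Why: The ruthenium benzylidene should exchange onto the terminal CH=CH2 of the diarylallyl unit (the more electron-rich alkene), the new alkylidene adds to the acryloyl C=C held ortho on the same benzene ring, and cycloreversion of the ruthenacyclobutane releases ethene and forms C6'=C7'. The closest known reaction is ring-closing metathesis of 1-(2-allylaryl)prop-2-en-1-ones to 4H-naphthalen-1-ones that tautomerise to 1-naphthols; here the allylic carbon carries a second aryl group. The ring that closes is the six-membered carbocycle C4a'–C5'–C6'–C7'–C8'–C8a', formed by intramolecular metathesis of two terminal alkenes with the new double bond inside the ring. Intermediate 25 has a C8'–H that is doubly benzylic and γ to the carbonyl, so its removal by Et3N and protonation on oxygen give the aromatic naphthol 26, with aromatisation as the driving force. No stereocentre is made: the C8' centre becomes the biaryl axis and both epimers of 24 converge on the atropo-diastereomers of 26. The step needs ring closure to beat cross-metathesis and double-bond migration and the catalyst to stay active, which the ortho placement of the two alkenes, high dilution, the mild temperature and the carbamate-masked nitrogen are meant to secure.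

Step 15
Reactants: 26 naphthol
Product: 27 methyl (1R,3S)-5-(4,5-dimethoxy-7-methylnaphthalen-1-yl)-6,8-dimethoxy-1,3-dimethyl-3,4-dihydroisoquinoline-2(1H)-carboxylate
Conditions: MeI, K2CO3, acetone, reflux
Reagents that add atoms: iodomethane, CI
Why: Williamson O-methylation of the naphthol through its potassium naphtholate should be clean, since the peri methoxy group only slows the alkylation and no other acidic site is present.

Step 16
Reactants: 27 carbamate
Product: 28 (1R,3S)-5-(4,5-dimethoxy-7-methylnaphthalen-1-yl)-6,8-dimethoxy-1,2,3-trimethyl-1,2,3,4-tetrahydroisoquinoline (target)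
Conditions: LiAlH4, THF, reflux; then H2O
Reagents that add atoms: none
Why: LiAlH4 reduction of the methyl carbamate (hydride addition, loss of methoxide to an iminium ion, second hydride addition) turns N–CO2Me into N–CH3 without affecting the aryl ethers, the naphthalene or the C1 and C3 centres.

**Compound list**

1 | tert-butyl N-[(2S)-1-hydroxypropan-2-yl]carbamate (N-Boc-L-alaninol) | C[C@H](NC(=O)OC(C)(C)C)CO | starting material
2 | tert-butyl (4S)-4-methyl-1,2,3-oxathiazolidine-3-carboxylate 2-oxide (both sulfur epimers) | C[C@H]1COS(=O)N1C(=O)OC(C)(C)C | intermediate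
3 | tert-butyl (4S)-4-methyl-1,2,3-oxathiazolidine-3-carboxylate 2,2-dioxide | C[C@H]1COS(=O)(=O)N1C(=O)OC(C)(C)C | intermediate
4 | 1-bromo-3,5-dimethoxybenzene | COc1cc(Br)cc(OC)c1 | starting material
5 | (3,5-dimethoxyphenyl)magnesium bromide | COc1cc([Mg]Br)cc(OC)c1 | intermediate
6 | bromomagnesium N-(tert-butoxycarbonyl)-N-[(2S)-1-(3,5-dimethoxyphenyl)propan-2-yl]sulfamate | C[C@H](N(C(=O)OC(C)(C)C)S(=O)(=O)O[Mg]Br)Cc1cc(OC)cc(OC)c1 | intermediate
7 | tert-butyl N-[(2S)-1-(3,5-dimethoxyphenyl)propan-2-yl]carbamate | C[C@H](NC(=O)OC(C)(C)C)Cc1cc(OC)cc(OC)c1 | intermediate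
8 | (2S)-1-(3,5-dimethoxyphenyl)propan-2-aminium chloride | C[C@H]([NH3+])Cc1cc(OC)cc(OC)c1.[Cl-] | intermediate
9 | N-[(2S)-1-(3,5-dimethoxyphenyl)propan-2-yl]acetamide | C[C@H](NC(C)=O)Cc1cc(OC)cc(OC)c1 | intermediate
10 | (3S)-6,8-dimethoxy-1,3-dimethyl-3,4-dihydroisoquinoline | COc1cc(OC)c2c(c1)C[C@H](C)N=C2C | intermediate
11 | (1R,3S)-6,8-dimethoxy-1,3-dimethyl-1,2,3,4-tetrahydroisoquinoline | COc1cc(OC)c2c(c1)C[C@H](C)N[C@@H]2C | intermediate
12 | methyl (1R,3S)-6,8-dimethoxy-1,3-dimethyl-3,4-dihydroisoquinoline-2(1H)-carboxylate | COc1cc(OC)c2c(c1)C[C@H](C)N(C(=O)OC)[C@@H]2C | intermediate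
13 | methyl (1R,3S)-5-bromo-6,8-dimethoxy-1,3-dimethyl-3,4-dihydroisoquinoline-2(1H)-carboxylate | COc1cc(OC)c2c(c1Br)C[C@H](C)N(C(=O)OC)[C@@H]2C | intermediate
14 | 3-methoxy-5-methylbenzaldehyde | COc1cc(C)cc(C=O)c1 | starting material
15 | lithium {[2-(dimethylamino)ethyl](methyl)amino}(3-methoxy-5-methylphenyl)methanolate | COc1cc(C)cc(C(O[Li])N(C)CCN(C)C)c1 | intermediate
16 | lithium {[2-(dimethylamino)ethyl](methyl)amino}(2-lithio-3-methoxy-5-methylphenyl)methanolate | COc1cc(C)cc(C(O[Li])N(C)CCN(C)C)c1[Li] | intermediate
17 | lithium (2-bromo-3-methoxy-5-methylphenyl){[2-(dimethylamino)ethyl](methyl)amino}methanolate | COc1cc(C)cc(C(O[Li])N(C)CCN(C)C)c1Br | intermediate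
18 | 2-bromo-3-methoxy-5-methylbenzaldehyde | COc1cc(C)cc(C=O)c1Br | intermediate
19 | methyl (1R,3S)-5-lithio-6,8-dimethoxy-1,3-dimethyl-3,4-dihydroisoquinoline-2(1H)-carboxylate | COc1cc(OC)c2c(c1[Li])C[C@H](C)N(C(=O)OC)[C@@H]2C | intermediate
20 | methyl (1R,3S)-5-[(2-bromo-3-methoxy-5-methylphenyl)(hydroxy)methyl]-6,8-dimethoxy-1,3-dimethyl-3,4-dihydroisoquinoline-2(1H)-carboxylate (both carbinol epimers) | COc1cc(OC)c2c(c1C(O)c3cc(C)cc(OC)c3Br)C[C@H](C)N(C(=O)OC)[C@@H]2C | intermediate
21 | methyl (1R,3S)-5-[1-(2-bromo-3-methoxy-5-methylphenyl)prop-2-en-1-yl]-6,8-dimethoxy-1,3-dimethyl-3,4-dihydroisoquinoline-2(1H)-carboxylate (both C8' epimers) | COc1cc(OC)c2c(c1C(C=C)c3cc(C)cc(OC)c3Br)C[C@H](C)N(C(=O)OC)[C@@H]2C | intermediate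
22 | methyl (1R,3S)-5-[1-(2-lithio-3-methoxy-5-methylphenyl)prop-2-en-1-yl]-6,8-dimethoxy-1,3-dimethyl-3,4-dihydroisoquinoline-2(1H)-carboxylate | COc1cc(OC)c2c(c1C(C=C)c3cc(C)cc(OC)c3[Li])C[C@H](C)N(C(=O)OC)[C@@H]2C | intermediate
23 | methyl (1R,3S)-5-{1-[2-(1-hydroxyprop-2-en-1-yl)-3-methoxy-5-methylphenyl]prop-2-en-1-yl}-6,8-dimethoxy-1,3-dimethyl-3,4-dihydroisoquinoline-2(1H)-carboxylate (diastereomer mixture) | COc1cc(OC)c2c(c1C(C=C)c3cc(C)cc(OC)c3C(O)C=C)C[C@H](C)N(C(=O)OC)[C@@H]2C | intermediate
24 | methyl (1R,3S)-5-[1-(2-acryloyl-3-methoxy-5-methylphenyl)prop-2-en-1-yl]-6,8-dimethoxy-1,3-dimethyl-3,4-dihydroisoquinoline-2(1H)-carboxylate (both C8' epimers) | COc1cc(OC)c2c(c1C(C=C)c3cc(C)cc(OC)c3C(=O)C=C)C[C@H](C)N(C(=O)OC)[C@@H]2C | intermediate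
25 | methyl (1R,3S)-6,8-dimethoxy-5-(5-methoxy-7-methyl-4-oxo-1,4-dihydronaphthalen-1-yl)-1,3-dimethyl-3,4-dihydroisoquinoline-2(1H)-carboxylate (both C8' epimers) | COc1cc(OC)c2c(c1C3C=CC(=O)c4c(OC)cc(C)cc43)C[C@H](C)N(C(=O)OC)[C@@H]2C | intermediate
26 | methyl (1R,3S)-5-(4-hydroxy-5-methoxy-7-methylnaphthalen-1-yl)-6,8-dimethoxy-1,3-dimethyl-3,4-dihydroisoquinoline-2(1H)-carboxylate | COc1cc(OC)c2c(c1-c3ccc(O)c4c(OC)cc(C)cc34)C[C@H](C)N(C(=O)OC)[C@@H]2C | intermediate
27 | methyl (1R,3S)-5-(4,5-dimethoxy-7-methylnaphthalen-1-yl)-6,8-dimethoxy-1,3-dimethyl-3,4-dihydroisoquinoline-2(1H)-carboxylate | COc1cc(OC)c2c(c1-c3ccc(OC)c4c(OC)cc(C)cc34)C[C@H](C)N(C(=O)OC)[C@@H]2C | intermediate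
28 | (1R,3S)-5-(4,5-dimethoxy-7-methylnaphthalen-1-yl)-6,8-dimethoxy-1,2,3-trimethyl-1,2,3,4-tetrahydroisoquinoline | COc1cc(OC)c2c(c1-c3ccc(OC)c4c(OC)cc(C)cc34)C[C@H](C)N(C)[C@@H]2C | target

**Step count**

Total: 16 steps. Longest linear sequence: 15 steps (steps 1–8 and 10–16, from 1); step 9 is the only side branch.

**Steps most likely to fail**

Step 11. The parent vinyl borate is a weaker ipso nucleophile than β-substituted alkenyl borates, so the diarylmethyl cation may instead be consumed by Friedel–Crafts attack on the electron-rich C7 position of a second molecule. Longer acid exposure could also ionise the C1–N bond and erode the cis relationship. The fallback sets out from 20 and brings in the two carbons at the alkyne oxidation level. The cation would be trapped with potassium trifluoro[(trimethylsilyl)ethynyl]borate and HBF4·OEt2 in MeCN, alkynyl borates being the most reactive partners known for this substitution, to give methyl (1R,3S)-5-[1-(2-bromo-3-methoxy-5-methylphenyl)-3-(trimethylsilyl)prop-2-yn-1-yl]-6,8-dimethoxy-1,3-dimethyl-3,4-dihydroisoquinoline-2(1H)-carboxylate F1. K2CO3 in MeOH at 0 °C would remove silicon to give methyl (1R,3S)-5-[1-(2-bromo-3-methoxy-5-methylphenyl)prop-2-yn-1-yl]-6,8-dimethoxy-1,3-dimethyl-3,4-dihydroisoquinoline-2(1H)-carboxylate F2. Semi-hydrogenation with H2 over Lindlar catalyst (Pd on CaCO3 poisoned with Pb(OAc)2, quinoline) would then come back to the route at 21.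

Step 14. Ruthenium hydride species may move the terminal double bond into conjugation with the two aryl rings, after which the six-membered ring can no longer close. Loading onto the hindered allylic alkene may also be so slow that the enone oligomerises by cross-metathesis. The fallback sets out from 23 and closes the ring at the alcohol oxidation level, where the second alkene is an unhindered allylic alcohol that takes up the catalyst readily. Second-generation Hoveyda–Grubbs catalyst (H2IMes)Cl2Ru=CH(2-iPrO-C6H4) in dilute CH2Cl2 would give methyl (1R,3S)-5-(4-hydroxy-5-methoxy-7-methyl-1,4-dihydronaphthalen-1-yl)-6,8-dimethoxy-1,3-dimethyl-3,4-dihydroisoquinoline-2(1H)-carboxylate F3. This compound would not be stored, to avoid dehydration, but oxidised directly with Dess–Martin periodinane and NaHCO3 to 25. Et3N would then give the naphthol, so the route is rejoined at 26.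

Step 12. The aryllithium or n-BuLi may take the doubly benzylic, allylic C8'–H instead of completing exchange and addition. Attack on the carbamate or anionic polymerisation of acrolein would also lower the return. The fallback sets out from 21 and avoids carbanions altogether. A carbonylative Stille coupling with Pd(PPh3)4 (zerovalent palladium), CO (5 bar) and tributyl(vinyl)stannane (2 equiv) in toluene at 90 °C would form the aryl vinyl ketone in one operation. It comes back to the route at 24, bypassing 23. The CO pressure and the excess stannane are chosen so that transmetalation of the acylpalladium intermediate outruns its addition to the neighbouring vinyl group.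

**Further compounds**

F1 | step 11 | methyl (1R,3S)-5-[1-(2-bromo-3-methoxy-5-methylphenyl)-3-(trimethylsilyl)prop-2-yn-1-yl]-6,8-dimethoxy-1,3-dimethyl-3,4-dihydroisoquinoline-2(1H)-carboxylate | COc1cc(OC)c2c(c1C(C#C[Si](C)(C)C)c3cc(C)cc(OC)c3Br)C[C@H](C)N(C(=O)OC)[C@@H]2C
F2 | step 11 | methyl (1R,3S)-5-[1-(2-bromo-3-methoxy-5-methylphenyl)prop-2-yn-1-yl]-6,8-dimethoxy-1,3-dimethyl-3,4-dihydroisoquinoline-2(1H)-carboxylate | COc1cc(OC)c2c(c1C(C#C)c3cc(C)cc(OC)c3Br)C[C@H](C)N(C(=O)OC)[C@@H]2C
F3 | step 14 | methyl (1R,3S)-5-(4-hydroxy-5-methoxy-7-methyl-1,4-dihydronaphthalen-1-yl)-6,8-dimethoxy-1,3-dimethyl-3,4-dihydroisoquinoline-2(1H)-carboxylate | COc1cc(OC)c2c(c1C3C=CC(O)c4c(OC)cc(C)cc43)C[C@H](C)N(C(=O)OC)[C@@H]2C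
F0 | step 12 | none | none
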